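(The earlier runs and the new flask were generated by integration on assumed constants, noise included.)

We want to know how far the electrophile has gone at 10 min, and how much of the unused nucleophile is then still free.

- Friday's: electrophile 11 mM; free base 22 mM; gas 3.7 mM (held); the very flask that is asked about, followed so far
- flask: electrophile 11 mM; free base 22.0 mM; gas 3.7 mM (held); time 10 min

Friday's run (percent of the electrophile charged)

| time / min | electrophile / % | target / % |
|---|---|---|
| 0.500 | 95.3 | 4.4 |
| 1.00 | 87.6 | 10.8 |
| 1.50 | 78.9 | 16.2 |
| 2.50 | 63.1 | 25.7 |
| 3.00 | 55.7 | 29.1 |
| 4.00 | 42.7 | 35.2 |

(readings scatter by 0.3 percentage points)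

1. part of the electrophile that has reacted at 10 min
2. share of the unused nucleophile that is free and not bound as protonated nucleophile, at 10 min

- at the start none of the gas is in solution
- the earlier runs do not show how much of nucleophile is bound; that part of a forecast is a guess

We begin with the balance of the electrophile, the limiting reagent among the charges. At 4.00 min on Friday, the electrophile used less the target seen leaves a gap of 22 percentage points, up from 1.6 points at 1.00 min. We suppose that this late gap is side product, made when a second electrophile meets target. Each first step sets one acid free, but the second step sets none, so the gap counts one acid for every two units. This acid share, the acid set free per electrophile reacted, reads 0.807.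

Friday's readings do not show where the acid goes, so this is our own commitment: it sits on the nucleophile, and free nucleophile stays near 3.7 mM. With the forecast's conversion, the bound amount is 8.26 mM and the free share is 30.9%.

The neighbouring flask looks nearly the same, differing in its 6.6 mM of electrophile. Its gas is the same, so we expect a similar conversion. Its charge of electrophile is smaller by a factor of 1.67, so if we hold the acid share as it is, its bound amount is smaller and its free share should end higher.

The forecast gives 93% (86% to 97%) and 75% (35% to 98%), saying “Most nucleophile is probably free, but the binding is a guess”. Its free share stands above ours.

The flask gives 93.7% reacted and 31.3% free.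

    electrophile + nucleophile → acid set free + target (k = 1.10 M⁻¹ s⁻¹)
    nucleophile + acid set free ⇌ protonated nucleophile, settled at all times (K = 1.90 × 10⁵ M⁻¹)
    acid set free + free base ⇌ salt of the base (K = 69.0 M⁻¹, k = 7.70 M⁻¹ s⁻¹)
    gas ⇌ nucleophile, rate k4*(csat - [nucleophile]) (kL = 0.0470 s⁻¹)
    electrophile + target → side product (k = 0.340 M⁻¹ s⁻¹)

The acid share with that conversion gives 8.32 mM; at 10.0 min the flask held 7.84 mM of protonated nucleophile and 0.0175 mM of salt of the base. For the neighbouring flask with 6.6 mM of electrophile, the same share gives 4.96 mM bound and a free share of 42.7%; that flask stood at 41.6%.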